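## Analysis of the target

Target 24 is a 1-aryl-1,2-dihydronaphthalene lignan. Ring A (methoxy groups on C6, C7 and C8) is fused through C4a and C8a to ring B, which holds the sp3 carbons C1 and C2 and the trisubstituted alkene C3=C4. In the numbering used here, C1 is the methine on C8a that carries the 3,4-dimethoxyphenyl group through C1′, C2 and C3 carry the hydroxymethyl carbons C2a and C3a, and C4 is the alkene CH on C4a. There are only two stereocentres, C1 (R) and C2 (S); they are vicinal CH centres, and the aryl group on C1 and C2a on C2 lie on opposite faces of ring B (trans). The styrene-type C3=C4 bond, the doubly benzylic C1–H and the allylic C2–H make ring B prone to double-bond migration and to aromatisation under acid, strong base or oxidants. Both arenes are electron-rich and are easily halogenated or oxidised, and C3a–OH is allylic. The synthesis is hard because neither stereocentre bears a heteroatom or sits next to a carbonyl group at the oxidation level of the target, because the two aryl groups on C1 differ only in their methoxy pattern, and because C1 is crowded by the two ortho substituents of ring A (C8–OMe and C4a). The strategy rests on one feature: C1 (H, C8a, C1′) and C2 (H, C2a, C3) are the pattern left when an aryl group and a carbon group add to opposite faces of a C1=C2 alkene attached to ring A. If C2 of that alkene carries boron, the boron left on C2 is the handle for C3, and a vinyl group on C4a supplies C4 for closure of ring B.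

## Retrosynthetic reasoning

**C3a–O and C3=C4 (24 ← 23 ← 22).** The last operation is removal of the silyl ether on C3a–O of 23, which is mild and leaves ring B alone. Ring B of 23 is opened at C3=C4, the only ring bond that touches no stereocentre. This gives diene 22, in which C4 is a vinyl group on C4a and C3 is a 1,1-disubstituted alkene. The forward metathesis has to form a six-membered, trisubstituted, styrene-type alkene under neutral conditions, with loss of the two terminal methylene groups.

**C2a–O (22 ← 21).** The hydroxyl group on C2a is traced back to a carbon–silicon bond. C2a can then be introduced as a carbon nucleophile on boron and not as an oxygenated electrophile. The forward oxidation must turn C–Si into C–OH without touching two alkenes and two electron-rich arenes, which calls for an alkoxysilane and a buffered peroxide. It is placed before ring closure so that the oxidant never meets the dihydronaphthalene.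

**C2–C3 (21 ← 15 + 17).** The sp3–sp2 bond at the C2 stereocentre is cut and replaced by a C2–B bond. The forward Zweifel olefination exchanges boron for the alkenyl carbon with retention and brings in C3, its exocyclic methylene and C3a with its oxygen in one piece. The alkenyl partner is lithium reagent 18, made in the flask from bromide 17, itself the silyl ether of alcohol 16. Cutting here leaves the secondary boronic ester 15, which is the direct product of the key step.

**C1–C1′ and C2–C2a together (15 ← 9 + 13 + 11).** These two bonds lie anti across C1–C2, so both are cut at once. This leads to the ring A (Z)-alkenylboronic ester 9, Grignard reagent 13 and aryl triflate 11, joined through borate 14. Making both bonds in one catalytic event across a (Z)-alkene lets the mechanism fix the relative configuration and the chiral ligand the absolute one, and it divides the molecule into three fragments of similar size. The forward reaction has to make palladium activate the borate alkene and not take the alkenyl group from boron, and it has to leave the ring A vinyl group alone. For that reason boron carries the hindered diol 7 and not a less hindered, more Lewis-basic ester.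

**B–C2 (9 ← 5 + 7, 7 ← 6).** The (Z)-alkenylboron unit is traced to terminal alkyne 5 by a trans-hydroboration, with boron parked first on a labile ligand (8) and then moved to diol 7. The forward step must add H and B anti across the triple bond and must not hydroborate the vinyl group. Diol 7 comes from diketone 6 by double methyl addition.

**Ring A substituents (5 ← 4 ← 3 ← 2 ← 1).** C4 (vinyl) is traced to the formyl carbon of 3 and the two alkyne carbons (C1, C2) to the bromide of 2, which comes from bromination of symmetrical 1. The alkyne is attached while the aldehyde is still present, because the ortho-formyl group activates the hindered C–Br bond.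

**Small fragments (11 ← 10, 13 ← 12).** Triflate 11 is the sulfonate of phenol 10, and Grignard reagent 13 is made from chloride 12.

## Alternatives that were turned down

**Alternative 1:** Biomimetic oxidative coupling.
- Disconnection: C2–C3 and C1–C8a are cut together. This leads to the mixed imide A1, in which a feruloyl and a sinapoyl arm hang on one nitrogen that also carries a 1-phenylethyl group, using the enantiomer that favours (1R,2S)-A2.
- Forward key step: one-electron oxidation of both phenols (FeCl3 or anodic) joins the two carbons α to the carbonyl groups (C2–C3). The syringyl ring then adds to the guaiacyl quinone methide (C1–C8a) to give imide A2.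
- For it: two C–C bonds and two rings form in one step from a precursor reached in a few steps from cheap phenolic cinnamic acids. The trans arrangement is the thermodynamic one.
- Against it for this target:
  - The only source of absolute configuration is a stereocentre on nitrogen, separated from C2 by rotatable bonds, so little facial bias is expected.
  - After the C2–C3 coupling either ring can attack either quinone methide, so a constitutional isomer is a likely by-product.
  - A2 has the wrong functional groups. Two phenols must be methylated and the imide must become two CH2OH groups. Hydride reduction of an imide tends to stop at a hydroxylactam or go on to an amine, so a basic ring opening is needed first, and that endangers C2 and the position of the C3=C4 bond.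
- Comparison: Alternative 1 is stronger in the number of steps to the carbon skeleton and in reagent cost. The chosen route offers catalyst-controlled absolute configuration, a mechanistically fixed relative configuration and the correct oxidation pattern from the start.

**Alternative 2:** Ring expansion of an indanone.
- Disconnection: C4 is removed. Ring B is contracted to indanone A3, whose carbonyl carbon (the later C3) is bonded to C4a.
- Forward key step: trimethylsilyldiazomethane adds to the BF3·OEt2-activated carbonyl group, and C4a migrates with loss of N2 to give 2-tetralone A4.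
- For it: both stereocentres are set beforehand in a rigid five-membered ring where trans is favoured. The migrating carbon C4a is electron-rich (para to the C7 methoxy group).
- Against it for this target:
  - The secondary carbon C2 can migrate in competition with C4a.
  - A4 is a β-silyloxy ketone with C2 next to the carbonyl group. Enolisation towards C2 epimerises it or expels the silyloxy group.
  - C3a is missing. It needs regioselective enol triflation towards C4, carbonylation, reduction and desilylation.
  - A3 needs an asymmetric synthesis of its own.
- Comparison: Alternative 2 is as strong or stronger in the predictability of the ring-forming chemistry. The chosen route is shorter, never places a carbonyl group next to C2, and brings C3 and C3a in together.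

**Alternative 3:** Carbenoid C–H insertion.
- Disconnection: only C1–C2 is cut. Ring B is opened to diazo ester A5, in which ring A carries an ortho 3,4-dimethoxybenzyl group and the vinyldiazoacetate unit.
- Forward key step: Rh2(S-DOSP)4 forms a rhodium vinylcarbenoid at C2, which inserts into the doubly benzylic C1–H bond and closes ring B to diester A6.
- For it: ring B and both stereocentres come from one catalytic step at a very activated C–H bond. A single hydride reduction of A6 would give 24, the shortest end-game of all the strategies.
- Against it for this target: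
  - The insertion must close a six-membered ring and not the usual five-membered one. It competes with cyclisation of the cis-vinyldiazo unit to a pyrazole and with addition of the carbenoid to the electron-rich arenes.
  - Enantio- and diastereocontrol of an intramolecular insertion by this catalyst is not assured.
  - The C2–H of A6 is α to one ester and γ to the other. The acidity that would let trans be reached by equilibration also opens the way to alkene migration and aromatisation.
- Comparison: Alternative 3 is stronger in step and atom economy. The chosen route offers a relative configuration fixed by a stereospecific anti addition, an absolute configuration from a well-mapped ligand, no acidic C2–H anywhere and no diazo compound.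

Key step: step 8

Assumption (boron ligand): boron carries the acenaphthoquinone-derived cis-diol 7 ("mac", B(mac) ester) and not pinacol, because β-substituted alkenylboron ate complexes of pinacol esters are known to divert into direct Suzuki–Miyaura transfer.

Assumption (ligand antipode): MandyPhos is 1,1′-bis[bis(4-methoxy-3,5-dimethylphenyl)phosphino]-2,2′-bis[(dimethylamino)(phenyl)methyl]ferrocene. Both antipodes are commercial. The one that leads to (1R,2R)-15 is chosen from the known sense of induction and confirmed on the first batch by correlation with 24.

Assumption (supply): 2 is also sold, in which case step 1 is skipped.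

## Route

Step 1
Reactants: 1 3,4,5-trimethoxybenzaldehyde
Product: 2 2-bromo-3,4,5-trimethoxybenzaldehyde
Conditions: NBS, CHCl3, reflux
Reagents that add atoms: N-bromosuccinimide, O=C1CCC(=O)N1Br
Why: Electrophilic aromatic bromination; the two free ring positions of 1 are equivalent and each is activated by an ortho and a para methoxy group, and the hindered, deactivated product should not react a second time.

Step 2
Reactants: 2 2-bromo-3,4,5-trimethoxybenzaldehyde
Product: 3 3,4,5-trimethoxy-2-[(trimethylsilyl)ethynyl]benzaldehyde
Conditions: ethynyltrimethylsilane, PdCl2(PPh3)2 (3 mol %), CuI (5 mol %), Et3N, THF, 60 °C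
Reagents that add atoms: ethynyltrimethylsilane, C#C[Si](C)(C)C
Why: Sonogashira coupling; the ortho-formyl group speeds oxidative addition into the otherwise electron-rich, doubly ortho-substituted C–Br bond, which is why the alkyne is attached before the aldehyde is methylenated, and the silyl cap prevents alkyne dimerisation.

Step 3
Reactants: 3 3,4,5-trimethoxy-2-[(trimethylsilyl)ethynyl]benzaldehyde
Product: 5 2-ethynyl-3,4,5-trimethoxystyrene, via silyl-capped enyne 4 (not isolated)
Conditions: Ph3PCH3Br, KOt-Bu, THF, 0 °C → rt; then K2CO3, MeOH, rt
Reagents that add atoms: methyltriphenylphosphonium bromide, C[P+](c1ccccc1)(c1ccccc1)c1ccccc1.[Br-]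
Why: Wittig methylenation of a non-enolisable aryl aldehyde gives 4, and methanolysis of the alkynyl C–Si bond in the same flask frees the terminal alkyne; the one-pot finish also evens out any desilylation already caused by the alkoxide base.

Step 4
Reactants: 6 acenaphthoquinone
Product: 7 cis-1,2-dimethyl-1,2-dihydroacenaphthylene-1,2-diol
Conditions: AlMe3 (4 equiv), toluene, 0 °C → rt; aq. NH4Cl work-up; recrystallisation
Reagents that add atoms: trimethylaluminium, C[Al](C)C
Why: Double 1,2-addition of methyl to a non-enolisable 1,2-diketone; the second methyl group should enter anti to the bulky aluminium alkoxide, which puts both hydroxyl groups on one face, and only this cis (meso) diol can bridge one boron atom, so any trans isomer is removed by crystallisation and cannot carry through.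

Step 5
Reactants: 5 2-ethynyl-3,4,5-trimethoxystyrene; 7 cis-1,2-dimethyl-1,2-dihydroacenaphthylene-1,2-diol
Product: 9 (Z)-2-(2,3,4-trimethoxy-6-vinylphenyl)vinylboronic acid B(mac) ester, via (Z)-alkenylboronic acid catechol ester 8 (not isolated)
Conditions: catecholborane, [Rh(cod)Cl]2 (1.5 mol %), P(i-Pr)3 (6 mol %), Et3N, cyclohexane, rt; then 7, rt
Reagents that add atoms: catecholborane, B1Oc2ccccc2O1
Why: Rh-catalysed trans-hydroboration of a terminal alkyne through a rhodium vinylidene (1,2-shift of the alkyne hydrogen, then B–H addition) puts boron on the terminal carbon cis to the aryl group, i.e. the (Z)-alkene; 5 is used in slight excess over the borane at room temperature so that no B–H is left for the vinyl group, and the labile catechol ester 8 is exchanged in the flask for the robust ester of the ditertiary diol 7.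

Step 6
Reactants: 10 3,4-dimethoxyphenol
Product: 11 3,4-dimethoxyphenyl trifluoromethanesulfonate
Conditions: Tf2O, pyridine, CH2Cl2, 0 °C
Reagents that add atoms: trifluoromethanesulfonic anhydride, O=S(=O)(OS(=O)(=O)C(F)(F)F)C(F)(F)F
Why: O-Sulfonylation of a phenol; the triflate is needed (not a halide) because its non-coordinating anion leaves palladium cationic in step 8.

Step 7
Reactants: 12 (chloromethyl)isopropoxydimethylsilane
Product: 13 (isopropoxydimethylsilyl)methylmagnesium chloride
Conditions: Mg turnings, BrCH2CH2Br (cat.), THF, 45–65 °C; used as a titrated solution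
Reagents that add atoms: magnesium, [Mg]
Why: Grignard formation by insertion of magnesium into the C–Cl bond; the hindered isopropoxy group on silicon is not displaced by the reagent, which makes 13 a storable hydroxymethyl anion equivalent.

Step 8
Reactants: 9 (Z)-2-(2,3,4-trimethoxy-6-vinylphenyl)vinylboronic acid B(mac) ester; 13 (isopropoxydimethylsilyl)methylmagnesium chloride; 11 3,4-dimethoxyphenyl trifluoromethanesulfonate
Product: 15 (1R,2R)-1-(3,4-dimethoxyphenyl)-3-(isopropoxydimethylsilyl)-1-(2,3,4-trimethoxy-6-vinylphenyl)propan-2-ylboronic acid B(mac) ester, via chloromagnesium alkenyl(silylmethyl)borate 14 (not isolated)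
Conditions: 9, 13 (1.1 equiv), THF, 0 °C → rt; then NaOTf (2 equiv), 11 (1.2 equiv), Pd(OAc)2 (3 mol %), MandyPhos (3.6 mol %), THF/DMSO, 40–60 °C
Reagents that add atoms: none
Why: Oxidative addition of 11 to zerovalent palladium gives a cationic aryl-palladium (divalent palladium, triflate outside the coordination sphere, chloride removed as NaCl) that binds the electron-rich alkene of borate 14 instead of exchanging ligands with boron. The silylmethyl group then shifts from boron to C2 on the face opposite to palladium while palladium forms a σ-bond to benzylic C1 (metal-induced 1,2-metallate rearrangement), and C–C reductive elimination with retention joins C1 to C1′ and returns zerovalent palladium. The closest known reaction type is the Pd(OAc)2/MandyPhos-catalysed enantioselective conjunctive cross-coupling of β-substituted alkenyl B(mac) ate complexes with aryl triflates, including Grignard-derived complexes run with NaOTf in THF/DMSO. No ring is closed. C2 is set by the anti relationship between the migrating carbon and palladium and C1 by the retentive reductive elimination, so the net anti addition across the (Z)-alkene fixes the relative configuration (aryl on C1 and C2a trans once ring B exists), and the absolute configuration of both centres follows from the alkene face that the chiral palladium complex binds. The step needs conjunctive coupling to beat direct alkenyl transfer to palladium, which the hindered, weakly Lewis-basic oxygen atoms of the mac ester secure, and it needs the borate alkene to outcompete the ring A vinyl group for palladium, which its anionic and far more nucleophilic character secures. Only the sp3 silylmethyl group can migrate, because the alkenyl group is the acceptor and the diol is tied back.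

Step 9
Reactants: 16 2-bromoprop-2-en-1-ol
Product: 17 (2-bromoallyloxy)(tert-butyl)dimethylsilane
Conditions: TBSCl, imidazole, CH2Cl2, 0 °C → rt
Reagents that add atoms: tert-butyldimethylsilyl chloride, CC(C)(C)[Si](C)(C)Cl
Why: Silylation of a primary allylic alcohol; the hydroxyl group must be masked before lithiation, and the bulky silyl group resists oxygen-to-carbon silyl migration in the alkenyllithium at −78 °C.

Step 10
Reactants: 17 (2-bromoallyloxy)(tert-butyl)dimethylsilane; 15 (1R,2R)-1-(3,4-dimethoxyphenyl)-3-(isopropoxydimethylsilyl)-1-(2,3,4-trimethoxy-6-vinylphenyl)propan-2-ylboronic acid B(mac) ester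
Product: 21 tert-butyl{[(3S,4R)-4-(3,4-dimethoxyphenyl)-3-[(isopropoxydimethylsilyl)methyl]-2-methylidene-4-(2,3,4-trimethoxy-6-vinylphenyl)butyl]oxy}dimethylsilane, via 2-lithio-3-(tert-butyldimethylsilyloxy)propene 18 (not isolated), via lithium alkenyl(alkyl)borate 19 (not isolated), via β-iodoalkylboronic ester 20 (not isolated)
Conditions: 17 (1.3 equiv), t-BuLi (2.5 equiv), Et2O, −78 °C; 15, THF, −78 °C; I2, THF, −78 °C; NaOMe, MeOH, −78 °C → rt; aq. Na2S2O3
Reagents that add atoms: none
Why: Zweifel olefination: 18 adds to boron to give borate 19, iodine activates the alkenyl group, C2 migrates from boron to carbon with retention (20), and methoxide-triggered anti elimination of boron and iodide leaves the 1,1-disubstituted alkene, so the C2 configuration of 15 is carried over unchanged (the descriptor changes from R to S only because C3 outranks boron). The t-BuLi is fully consumed by 17 before 15 is added, and at −78 °C the small excess of 18 should attack boron and not the alkoxysilane; partial exchange of isopropoxy for methoxy on silicon is harmless, since either group is oxidised in step 11.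

Step 11
Reactants: 21 tert-butyl{[(3S,4R)-4-(3,4-dimethoxyphenyl)-3-[(isopropoxydimethylsilyl)methyl]-2-methylidene-4-(2,3,4-trimethoxy-6-vinylphenyl)butyl]oxy}dimethylsilane
Product: 22 (2S)-3-[(tert-butyldimethylsilyloxy)methyl]-2-[(R)-(3,4-dimethoxyphenyl)(2,3,4-trimethoxy-6-vinylphenyl)methyl]but-3-en-1-ol
Conditions: KF, KHCO3, 30 % H2O2, THF/MeOH, rt → 40 °C
Reagents that add atoms: hydrogen peroxide, OO
Why: Tamao oxidation: fluoride and hydroperoxide give a hypervalent silyl peroxide in which C2a migrates from silicon to oxygen, and hydrolysis frees the primary alcohol; the buffered nucleophilic peroxide leaves unactivated alkenes, the arenes and the silyl ether alone, and no stereocentre is involved.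

Step 12
Reactants: 22 (2S)-3-[(tert-butyldimethylsilyloxy)methyl]-2-[(R)-(3,4-dimethoxyphenyl)(2,3,4-trimethoxy-6-vinylphenyl)methyl]but-3-en-1-ol
Product: 23 [(1R,2S)-3-[(tert-butyldimethylsilyloxy)methyl]-1-(3,4-dimethoxyphenyl)-6,7,8-trimethoxy-1,2-dihydronaphthalen-2-yl]methanol
Conditions: second-generation Grubbs catalyst (5 mol %), CH2Cl2, 40 °C
Reagents that add atoms: none
Why: Ring-closing metathesis; the ruthenium carbene loads on the monosubstituted styrene and closes onto the 1,1-disubstituted alkene to form the six-membered ring B with the trisubstituted C3=C4 bond, driven by loss of ethylene, and the neutral conditions leave C1 and C2 untouched.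

Step 13
Reactants: 23 [(1R,2S)-3-[(tert-butyldimethylsilyloxy)methyl]-1-(3,4-dimethoxyphenyl)-6,7,8-trimethoxy-1,2-dihydronaphthalen-2-yl]methanol
Product: 24 [(1R,2S)-1-(3,4-dimethoxyphenyl)-6,7,8-trimethoxy-1,2-dihydronaphthalene-2,3-diyl]dimethanol
Conditions: Bu4NF, THF, 0 °C → rt
Reagents that add atoms: none
Why: Fluoride cleavage of a primary silyl ether (Si–F bond formation); the conditions are short and cold, so that the dihydronaphthalene is not exposed to acid or to prolonged base.

## Compound list

1 | 3,4,5-trimethoxybenzaldehyde | COc1cc(C=O)cc(OC)c1OC | starting material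
2 | 2-bromo-3,4,5-trimethoxybenzaldehyde | COc1cc(C=O)c(Br)c(OC)c1OC | intermediate
3 | 3,4,5-trimethoxy-2-[(trimethylsilyl)ethynyl]benzaldehyde | COc1cc(C=O)c(C#C[Si](C)(C)C)c(OC)c1OC | intermediate
4 | trimethyl[(2,3,4-trimethoxy-6-vinylphenyl)ethynyl]silane (not isolated) | COc1cc(C=C)c(C#C[Si](C)(C)C)c(OC)c1OC | intermediate
5 | 2-ethynyl-3,4,5-trimethoxystyrene | COc1cc(C=C)c(C#C)c(OC)c1OC | intermediate
6 | acenaphthoquinone (acenaphthylene-1,2-dione) | O=C1C(=O)c2cccc3cccc1c23 | starting material
7 | cis-1,2-dimethyl-1,2-dihydroacenaphthylene-1,2-diol (meso, "mac" diol) | O[C@]1(C)c2cccc3cccc(c23)[C@]1(C)O | intermediate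
8 | (Z)-2-(2,3,4-trimethoxy-6-vinylphenyl)vinylboronic acid catechol ester (not isolated) | C=Cc1cc(OC)c(OC)c(OC)c1/C=C\B1Oc2ccccc2O1 | intermediate
9 | (Z)-2-(2,3,4-trimethoxy-6-vinylphenyl)vinylboronic acid B(mac) ester (cyclic ester with diol 7) | C=Cc1cc(OC)c(OC)c(OC)c1/C=C\B1O[C@]2(C)c3cccc4cccc(c34)[C@]2(C)O1 | intermediate
10 | 3,4-dimethoxyphenol | COc1ccc(O)cc1OC | starting material
11 | 3,4-dimethoxyphenyl trifluoromethanesulfonate | COc1ccc(OS(=O)(=O)C(F)(F)F)cc1OC | intermediate
12 | (chloromethyl)isopropoxydimethylsilane | CC(C)O[Si](C)(C)CCl | starting material
13 | (isopropoxydimethylsilyl)methylmagnesium chloride | CC(C)O[Si](C)(C)C[Mg]Cl | intermediate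
14 | chloromagnesium borate from 9 and 13: (Z)-alkenyl, silylmethyl and the diolate of 7 on boron (not isolated; configuration at boron not defined) | C=Cc1cc(OC)c(OC)c(OC)c1/C=C\[B-]1(C[Si](C)(C)OC(C)C)O[C@]2(C)c3cccc4cccc(c34)[C@]2(C)O1.[Mg+]Cl | intermediate
15 | (1R,2R)-1-(3,4-dimethoxyphenyl)-3-(isopropoxydimethylsilyl)-1-(2,3,4-trimethoxy-6-vinylphenyl)propan-2-ylboronic acid B(mac) ester | COc1ccc([C@H](c2c(C=C)cc(OC)c(OC)c2OC)[C@H](C[Si](C)(C)OC(C)C)B2O[C@]3(C)c4cccc5cccc(c45)[C@]3(C)O2)cc1OC | intermediate
16 | 2-bromoprop-2-en-1-ol | OCC(Br)=C | starting material
17 | (2-bromoallyloxy)(tert-butyl)dimethylsilane | C=C(Br)CO[Si](C)(C)C(C)(C)C | intermediate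
18 | 2-lithio-3-(tert-butyldimethylsilyloxy)propene (not isolated) | [Li]C(=C)CO[Si](C)(C)C(C)(C)C | intermediate
19 | lithium borate from 15 and 18 (not isolated; configuration at boron not defined) | COc1ccc([C@H](c2c(C=C)cc(OC)c(OC)c2OC)[C@H](C[Si](C)(C)OC(C)C)[B-]2(C(=C)CO[Si](C)(C)C(C)(C)C)O[C@]3(C)c4cccc5cccc(c45)[C@]3(C)O2)cc1OC.[Li+] | intermediate
20 | β-iodoalkylboronic B(mac) ester formed by the 1,2-shift (not isolated; the transient carbon bearing boron is not defined) | COc1ccc([C@H](c2c(C=C)cc(OC)c(OC)c2OC)[C@H](C[Si](C)(C)OC(C)C)C(CI)(CO[Si](C)(C)C(C)(C)C)B2O[C@]3(C)c4cccc5cccc(c45)[C@]3(C)O2)cc1OC | intermediate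
21 | tert-butyl{[(3S,4R)-4-(3,4-dimethoxyphenyl)-3-[(isopropoxydimethylsilyl)methyl]-2-methylidene-4-(2,3,4-trimethoxy-6-vinylphenyl)butyl]oxy}dimethylsilane | COc1ccc([C@H](c2c(C=C)cc(OC)c(OC)c2OC)[C@H](C[Si](C)(C)OC(C)C)C(=C)CO[Si](C)(C)C(C)(C)C)cc1OC | intermediate
22 | (2S)-3-[(tert-butyldimethylsilyloxy)methyl]-2-[(R)-(3,4-dimethoxyphenyl)(2,3,4-trimethoxy-6-vinylphenyl)methyl]but-3-en-1-ol | COc1ccc([C@H](c2c(C=C)cc(OC)c(OC)c2OC)[C@H](CO)C(=C)CO[Si](C)(C)C(C)(C)C)cc1OC | intermediate
23 | [(1R,2S)-3-[(tert-butyldimethylsilyloxy)methyl]-1-(3,4-dimethoxyphenyl)-6,7,8-trimethoxy-1,2-dihydronaphthalen-2-yl]methanol | COc1ccc([C@@H]2c3c(cc(OC)c(OC)c3OC)C=C(CO[Si](C)(C)C(C)(C)C)[C@H]2CO)cc1OC | intermediate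
24 | [(1R,2S)-1-(3,4-dimethoxyphenyl)-6,7,8-trimethoxy-1,2-dihydronaphthalene-2,3-diyl]dimethanol (CNP0274357.1) | COc1ccc([C@@H]2c3c(cc(OC)c(OC)c3OC)C=C(CO)[C@H]2CO)cc1OC | target

## Step count and least certain steps

Total step count: 13. Longest linear sequence: 9 steps (steps 1, 2, 3, 5, 8, 10, 11, 12, 13).

**Step 8 (key step).** Three processes are most likely to go wrong:
- The alkenyl group may be transferred directly from boron to palladium (Suzuki–Miyaura coupling to a stilbene). The β-aryl group favours this, and the twisted, doubly ortho-substituted ring A may hinder π-binding.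
- For the same reason the ligand may discriminate the two alkene faces poorly.
- The cationic aryl-palladium may insert into the ring A vinyl group (Heck reaction).

The fallback makes the same two bonds with the roles of the two aryl groups exchanged, which removes the hindered (Z)-alkenylboron unit. It sets out from 2, 7 and 13 and comes back at 15. Aldehyde 2 is methylenated (Ph3PCH3Br, KOt-Bu) to 2-bromo-3,4,5-trimethoxystyrene F1. F1 is lithiated (n-BuLi, −78 °C), borylated with B(OMe)3 and oxidised (H2O2, NaOH) to 2,3,4-trimethoxy-6-vinylphenol F2, which is triflated (Tf2O, pyridine) to 2,3,4-trimethoxy-6-vinylphenyl trifluoromethanesulfonate F3. Commercial 4-ethynyl-1,2-dimethoxybenzene is hydroborated with catecholborane (uncatalysed syn addition, 70 °C) to (E)-2-(3,4-dimethoxyphenyl)vinylboronic acid catechol ester F4 and exchanged with 7 to (E)-2-(3,4-dimethoxyphenyl)vinylboronic acid B(mac) ester F5. The chloromagnesium borate F6 formed from F5 and 13 is coupled with F3 under the conditions of step 8. Anti addition of the ring A aryl group (to C1) and the silylmethyl group (to C2) across this (E)-alkene gives the same relative configuration as in 15. The ligand antipode is chosen accordingly.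

**Step 5.** The rhodium hydride and boryl species may also hydroborate the ortho vinyl group, the rhodium vinylidene may cyclise onto it, and the (Z)-alkene may isomerise to (E) if the reaction is left too long. The fallback avoids the vinylidene altogether. It sets out from 5 and 7 and comes back at 9. Alkyne 5 is deprotonated (n-BuLi, THF, −78 °C), borylated with B(OiPr)3, treated with anhydrous HCl in Et2O and esterified in the same flask with 7 to [(2,3,4-trimethoxy-6-vinylphenyl)ethynyl]boronic acid B(mac) ester F7. Syn-hydrozirconation with Cp2Zr(H)Cl (1.05 equiv, THF, rt), in which zirconium goes to the boron-bearing carbon, followed by hydrolysis of the C–Zr bond with water, leaves the aryl group and boron cis.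

**Step 10.** Borate formation at the crowded secondary carbon may be incomplete. The alkenyllithium may attack the alkoxysilane, or the Si–O bond may be lost during handling of 15 and 21. The fallback replaces the alkoxysilane by a phenylsilane, which is inert to organolithium reagents and to silica. It sets out from 9, 11 and 17 and comes back at 24. Compound 9 is coupled with commercial (dimethylphenylsilyl)methylmagnesium chloride and 11 as in step 8 to give (1R,2R)-1-(3,4-dimethoxyphenyl)-3-(dimethylphenylsilyl)-1-(2,3,4-trimethoxy-6-vinylphenyl)propan-2-ylboronic acid B(mac) ester F8. Zweifel olefination with 17 as in step 10 gives the phenylsilyl diene F9. A nucleophilic Fleming–Tamao oxidation (t-BuOOH, KH, Bu4NF, DMF, rt → 70 °C) removes the phenyl group from silicon, oxidises the C2a–Si bond and cleaves the silyl ether in one operation. It gives (2S)-2-[(R)-(3,4-dimethoxyphenyl)(2,3,4-trimethoxy-6-vinylphenyl)methyl]-3-methylidenebutane-1,4-diol F10, which is closed with the second-generation Grubbs catalyst directly to 24.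

## Further compounds

F1 | step 8 | 2-bromo-3,4,5-trimethoxystyrene | COc1cc(C=C)c(Br)c(OC)c1OC
F2 | step 8 | 2,3,4-trimethoxy-6-vinylphenol | COc1cc(C=C)c(O)c(OC)c1OC
F3 | step 8 | 2,3,4-trimethoxy-6-vinylphenyl trifluoromethanesulfonate | COc1cc(C=C)c(OS(=O)(=O)C(F)(F)F)c(OC)c1OC
F4 | step 8 | (E)-2-(3,4-dimethoxyphenyl)vinylboronic acid catechol ester | COc1ccc(/C=C/B2Oc3ccccc3O2)cc1OC
F5 | step 8 | (E)-2-(3,4-dimethoxyphenyl)vinylboronic acid B(mac) ester | COc1ccc(/C=C/B2O[C@]3(C)c4cccc5cccc(c45)[C@]3(C)O2)cc1OC
F6 | step 8 | chloromagnesium borate from F5 and 13 | COc1ccc(/C=C/[B-]2(C[Si](C)(C)OC(C)C)O[C@]3(C)c4cccc5cccc(c45)[C@]3(C)O2)cc1OC.[Mg+]Cl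
F7 | step 5 | [(2,3,4-trimethoxy-6-vinylphenyl)ethynyl]boronic acid B(mac) ester | C=Cc1cc(OC)c(OC)c(OC)c1C#CB1O[C@]2(C)c3cccc4cccc(c34)[C@]2(C)O1
F8 | step 10 | (1R,2R)-1-(3,4-dimethoxyphenyl)-3-(dimethylphenylsilyl)-1-(2,3,4-trimethoxy-6-vinylphenyl)propan-2-ylboronic acid B(mac) ester | COc1ccc([C@H](c2c(C=C)cc(OC)c(OC)c2OC)[C@H](C[Si](C)(C)c2ccccc2)B2O[C@]3(C)c4cccc5cccc(c45)[C@]3(C)O2)cc1OC
F9 | step 10 | tert-butyl{[(3S,4R)-4-(3,4-dimethoxyphenyl)-3-[(dimethylphenylsilyl)methyl]-2-methylidene-4-(2,3,4-trimethoxy-6-vinylphenyl)butyl]oxy}dimethylsilane | COc1ccc([C@H](c2c(C=C)cc(OC)c(OC)c2OC)[C@H](C[Si](C)(C)c2ccccc2)C(=C)CO[Si](C)(C)C(C)(C)C)cc1OC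
F10 | step 10 | (2S)-2-[(R)-(3,4-dimethoxyphenyl)(2,3,4-trimethoxy-6-vinylphenyl)methyl]-3-methylidenebutane-1,4-diol | COc1ccc([C@H](c2c(C=C)cc(OC)c(OC)c2OC)[C@H](CO)C(=C)CO)cc1OC
A1 | alternative 1 | N-feruloyl-N-sinapoyl-1-phenylethylamine (mixed imide; the structures of A1 and A2 do not show the hand of the 1-phenylethyl group) | COc1cc(/C=C/C(=O)N(C(C)c2ccccc2)C(=O)/C=C/c2cc(OC)c(O)c(OC)c2)ccc1O
A2 | alternative 1 | trans-1-(4-hydroxy-3-methoxyphenyl)-7-hydroxy-6,8-dimethoxy-1,2-dihydronaphthalene-2,3-dicarboximide, N-(1-phenylethyl) | Oc1ccc([C@@H]2c3c(cc(OC)c(O)c3OC)C=C4C(=O)N(C(C)c5ccccc5)C(=O)[C@@H]24)cc1OC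
A3 | alternative 2 | trans-3-(3,4-dimethoxyphenyl)-2-(tert-butyldimethylsilyloxymethyl)-4,5,6-trimethoxyindan-1-one | COc1ccc([C@@H]2c3c(cc(OC)c(OC)c3OC)C(=O)[C@H]2CO[Si](C)(C)C(C)(C)C)cc1OC
A4 | alternative 2 | trans-4-(3,4-dimethoxyphenyl)-3-(tert-butyldimethylsilyloxymethyl)-5,6,7-trimethoxy-3,4-dihydronaphthalen-2(1H)-one | COc1ccc([C@@H]2c3c(cc(OC)c(OC)c3OC)CC(=O)[C@H]2CO[Si](C)(C)C(C)(C)C)cc1OC
A5 | alternative 3 | dimethyl (E)-2-diazo-3-[2-(3,4-dimethoxybenzyl)-3,4,5-trimethoxybenzylidene]succinate | COC(=O)C(=[N+]=[N-])/C(C(=O)OC)=C\c1cc(OC)c(OC)c(OC)c1Cc1ccc(OC)c(OC)c1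
A6 | alternative 3 | dimethyl trans-1-(3,4-dimethoxyphenyl)-6,7,8-trimethoxy-1,2-dihydronaphthalene-2,3-dicarboxylate | COc1ccc([C@@H]2c3c(cc(OC)c(OC)c3OC)C=C(C(=O)OC)[C@H]2C(=O)OC)cc1OC
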